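**Plan**

1. Ring numbering used here: C1(Me)=C2H–C3H(benzofuranyl)–C4H(aroyl)–C5H(aryl)–C6H2. The retrosynthesis cuts, in order: the seven aryl O–Si bonds; the ring bond C3–C4, re-joined as C1–C4 so that the cyclohexene contracts to a 2-alkenylcyclobutyl ketone; C5–aryl; C4–C(=O); the four-membered ring (back to an enone and a cyclopropylidene unit); the enone C=C; the furan ring and the formyl C–C bond.
2. Forward order: benzofuran ring (Sonogashira/cyclisation) → enone → cyclobutanone → 1-aroylcyclobutene → 2-aryl-1-aroyl-4-methyl-4-alkenylcyclobutane → ring expansion of the four-ring to the six-ring → desilylation.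
3. Enabling feature: C4 is α to the aryl ketone, and C3 is the benzofuranyl-substituted end of the allyl unit C1(Me)=C2–C3. The C3–C4 bond can therefore form by collapse of an enolate/allyl-cation pair, and that pair is what heterolysis of the strained vicinal donor–acceptor bond C1–C4 of the cyclobutane releases.
4. Stereochemistry: only C5 is set by a catalyst (Rh/chiral diene conjugate arylation). C3 and C4 are relayed from C5 in the ring expansion (chair-like closure, all substituents equatorial). C1 and C4 of the cyclobutane need no control because both become planar in that step.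

Key step: step 14

Abbreviations: TBS = tert-butyldimethylsilyl; BF = 4,6-bis(TBS-oxy)-2-[3-(TBS-oxy)phenyl]-1-benzofuran-5-yl; RA = 2,4-bis(TBS-oxy)phenyl.

Assumption: the sense of induction of the Rh/chiral diene catalyst on the cyclobutenyl ketone is fixed by the choice of ligand enantiomer; the enantiomer that gives the (2S) aryl-bearing carbon of 32 is used, and its antipode would give the mirror-image series.

**Route**

Step 1
Reactants: 1 4-bromobenzene-1,3-diol; 2 tert-butyldimethylsilyl chloride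
Product: 3 1-bromo-2,4-bis(TBS-oxy)benzene
Conditions: TBSCl (2.2 equiv), imidazole, DMF, rt
Reagents that add atoms: 2 tert-butyldimethylsilyl chloride, C[Si](C)(Cl)C(C)(C)C
Why: Imidazole-mediated silylation of both phenols; silyl ethers are used on all seven phenols so that the final deprotection needs only buffered fluoride and no acid.

Step 2
Reactants: 3 1-bromo-2,4-bis(TBS-oxy)benzene; 4 triisopropyl borate; 5 water
Product: 8 [2,4-bis(TBS-oxy)phenyl]boronic acid, via aryllithium 6 (not isolated), via diisopropyl boronate 7 (not isolated)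
Conditions: B(OiPr)3, then n-BuLi added (in situ quench), THF/toluene, −78 °C; cold 1 M HCl work-up
Reagents that add atoms: 4 triisopropyl borate, CC(C)OB(OC(C)C)OC(C)C; 5 water, O
Why: Bromine–lithium exchange with the borate already present traps the ortho-silyloxy aryllithium before O→C silyl migration can occur, and hydrolysis of the boronate gives the boronic acid.

Step 3
Reactants: 9 benzene-1,3,5-triol (phloroglucinol); 2 tert-butyldimethylsilyl chloride
Product: 10 5-(TBS-oxy)benzene-1,3-diol
Conditions: TBSCl (1.0 equiv), imidazole, DMF, 0 °C; chromatographic separation from bis-ether and recovered triol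
Reagents that add atoms: 2 tert-butyldimethylsilyl chloride, C[Si](C)(Cl)C(C)(C)C
Why: Statistical monosilylation of a C3-symmetric triol should give a single constitutional mono-ether, and the unreacted triol can be recycled.

Step 4
Reactants: 10 5-(TBS-oxy)benzene-1,3-diol; 11 iodine
Product: 12 5-(TBS-oxy)-2-iodobenzene-1,3-diol
Conditions: I2, NaHCO3, THF/H2O, 0 °C
Reagents that add atoms: 11 iodine, II
Why: Iodination under bicarbonate conditions goes to the carbon between the two free hydroxyl groups, as is established for resorcinol and 5-substituted resorcinols, and the symmetric product makes the later furan closure unambiguous.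

Step 5
Reactants: 13 3-ethynylphenol; 2 tert-butyldimethylsilyl chloride
Product: 14 tert-butyl(3-ethynylphenoxy)dimethylsilane
Conditions: TBSCl, imidazole, CH2Cl2, rt
Reagents that add atoms: 2 tert-butyldimethylsilyl chloride, C[Si](C)(Cl)C(C)(C)C
Why: Routine phenol silylation, needed so that only one free phenol is present in the later ortho-formylation.

Step 6
Reactants: 12 5-(TBS-oxy)-2-iodobenzene-1,3-diol; 14 tert-butyl(3-ethynylphenoxy)dimethylsilane
Product: 16 6-(TBS-oxy)-2-[3-(TBS-oxy)phenyl]-1-benzofuran-4-ol, via alkynylresorcinol 15 (not isolated)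
Conditions: PdCl2(PPh3)2 (cat.), CuI (cat.), Et3N, DMF, 60 °C
Reagents that add atoms: 14 tert-butyl(3-ethynylphenoxy)dimethylsilane, C#Cc1cccc(O[Si](C)(C)C(C)(C)C)c1
Why: Sonogashira coupling followed by metal-promoted 5-endo-dig attack of a flanking phenol on the alkyne; the two hydroxyl groups are equivalent, so only one benzofuran can form and it keeps a free 4-OH.

Step 7
Reactants: 16 6-(TBS-oxy)-2-[3-(TBS-oxy)phenyl]-1-benzofuran-4-ol; 17 paraformaldehyde
Product: 19 4-hydroxy-6-(TBS-oxy)-2-[3-(TBS-oxy)phenyl]-1-benzofuran-5-carbaldehyde, via hydroxymethylphenol 18 (not isolated)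
Conditions: MgCl2, Et3N, (CH2O)n, THF, reflux; cold dilute HCl work-up
Reagents that add atoms: 17 paraformaldehyde (formaldehyde unit), C=O
Why: Casnati–Skattebøl ortho-formylation, in which the magnesium phenoxide delivers formaldehyde only to a free ortho carbon; C5 is the only one (the other ortho carbon is the ring-fusion atom), and the hydroxymethyl intermediate is oxidised in situ by a second formaldehyde.

Step 8
Reactants: 19 4-hydroxy-6-(TBS-oxy)-2-[3-(TBS-oxy)phenyl]-1-benzofuran-5-carbaldehyde; 20 tert-butyldimethylsilyl trifluoromethanesulfonate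
Product: 21 4,6-bis(TBS-oxy)-2-[3-(TBS-oxy)phenyl]-1-benzofuran-5-carbaldehyde (BF–CHO)
Conditions: TBSOTf, 2,6-lutidine, CH2Cl2, 0 °C
Reagents that add atoms: 20 tert-butyldimethylsilyl trifluoromethanesulfonate, C[Si](C)(OS(=O)(=O)C(F)(F)F)C(C)(C)C
Why: The hydrogen-bonded, flanked phenol needs the silyl triflate, and protecting it prevents ortho-hydroxystyrene side reactions later.

Step 9
Reactants: 21 BF–CHO; 22 1-(triphenyl-λ5-phosphanylidene)propan-2-one
Product: 23 (E)-4-(BF)but-3-en-2-one
Conditions: Ph3P=CHC(O)CH3, toluene, 100 °C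
Reagents that add atoms: 22 1-(triphenyl-λ5-phosphanylidene)propan-2-one, CC(=O)C=P(c1ccccc1)(c1ccccc1)c1ccccc1
Why: Wittig reaction of a stabilised ylide should give the (E)-enone under neutral conditions that leave the aryl silyl ethers intact.

Step 10
Reactants: 23 (E)-4-(BF)but-3-en-2-one; 24 cyclopropyldiphenylsulfonium tetrafluoroborate
Product: 26 2-methyl-2-[(E)-2-(BF)ethenyl]cyclobutan-1-one (racemic), via oxaspiropentane 25 (not isolated)
Conditions: sulfonium salt, KHMDS, DME, −45 → 0 °C; then LiBF4 (cat.), benzene, rt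
Reagents that add atoms: 24 cyclopropyldiphenylsulfonium tetrafluoroborate, c1ccc(cc1)[S+](C1CC1)c1ccccc1.F[B-](F)(F)F
Why: Sulfonium-ylide cyclobutanone spiroannulation, in which the unstabilised ylide epoxidises the carbonyl group (Corey–Chaykovsky type) and Lewis-acid opening of the allylic C–O bond triggers cyclopropylcarbinyl-to-cyclobutyl ring expansion; the quaternary carbon forms racemic, which is immaterial because it becomes sp2 in step 14.

Step 11
Reactants: 26 2-methyl-2-[(E)-2-(BF)ethenyl]cyclobutan-1-one; 27 N-phenylbis(trifluoromethanesulfonimide)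
Product: 29 4-methyl-4-[(E)-2-(BF)ethenyl]cyclobut-1-en-1-yl trifluoromethanesulfonate (racemic), via potassium enolate 28 (not isolated)
Conditions: KHMDS, THF, −78 °C; PhNTf2, −78 → 0 °C
Reagents that add atoms: 27 N-phenylbis(trifluoromethanesulfonimide), O=S(=O)(N(c1ccccc1)S(=O)(=O)C(F)(F)F)C(F)(F)F
Why: The ketone has only one α-CH2 group, so the enolate is regiodefined and O-triflation gives the cyclobutenyl triflate.

Step 12
Reactants: 29 cyclobutenyl triflate; 30 carbon monoxide; 8 [2,4-bis(TBS-oxy)phenyl]boronic acid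
Product: 31 (RA){4-methyl-4-[(E)-2-(BF)ethenyl]cyclobut-1-en-1-yl}methanone (racemic)
Conditions: PdCl2(dppf) (cat.), CO (1 atm), K2CO3, toluene, 50 °C
Reagents that add atoms: 30 carbon monoxide, [C-]#[O+]; 8 [2,4-bis(TBS-oxy)phenyl]boronic acid, OB(O)c1ccc(O[Si](C)(C)C(C)(C)C)cc1O[Si](C)(C)C(C)(C)C
Why: Carbonylative Suzuki–Miyaura coupling (oxidative addition, CO insertion, transmetalation, reductive elimination) installs the aryl ketone on C4 in one step, at a temperature kept low enough to avoid electrocyclic opening of the cyclobutene.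

Step 13
Reactants: 31 1-aroylcyclobutene; 8 [2,4-bis(TBS-oxy)phenyl]boronic acid
Product: 32 (RA){(1R,2S)-2-(RA)-4-methyl-4-[(E)-2-(BF)ethenyl]cyclobutyl}methanone (both epimers at the quaternary carbon)
Conditions: [RhCl(C2H4)2]2 (cat.), chiral bicyclo[2.2.2]octadiene ligand (Ph-bod*, enantiomer as assumed above), KOH (10 mol %), dioxane/H2O 10:1, 40 °C
Reagents that add atoms: 8 [2,4-bis(TBS-oxy)phenyl]boronic acid, OB(O)c1ccc(O[Si](C)(C)C(C)(C)C)cc1O[Si](C)(C)C(C)(C)C
Why: Hayashi–Miyaura asymmetric 1,4-addition, in which the aryl–Rh(diene) species carbometalates the strained enone on the face chosen by the ligand; this sets the aryl-bearing carbon (2S) under catalyst control in both enantiomers of the substrate (methyl and alkenyl on the quaternary carbon are nearly isosteric), and protonation should give mainly the trans ketone.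

Step 14
Reactants: 32 2-aryl-1-aroyl-4-methyl-4-alkenylcyclobutane
Product: 34 (RA)[(1R,2R,6S)-2-(BF)-6-(RA)-4-methylcyclohex-3-en-1-yl]methanone, via zwitterion 33 (not isolated)
Conditions: Sc(OTf)3 (10 mol %), CH2Cl2, −40 → 0 °C
Reagents that add atoms: none
Why: Proposed new method: Sc(III) bound to the aryl ketone should heterolyse the strained C1–C4 bond of 32, the one ring bond that joins a tertiary carbon carrying a vinylogous, oxygen-rich benzofuranyl donor to the ketone α-carbon, and the resulting scandium enolate/1-aryl-3-methylallyl cation pair 33 should reclose at the aryl-bearing allyl terminus C3, where the charge is concentrated, because this path sheds the cyclobutane strain whereas reclosure at C1 only returns 32. The closest known reaction types are the Lewis-acid opening of donor–acceptor cyclobutanes to 1,4-zwitterions and the Lewis-acid isomerisation of 2-vinylcyclobutyl carbonyl [2+2] adducts into the formal [4+2] cyclohexenes (a stepwise 1,3-shift), with the hole-catalysed and thermal vinylcyclobutane–cyclohexene rearrangements as further relatives. The six-membered ring closes by attack of the exocyclic enolate carbon C4 on the distal allyl terminus C3 (6-endo with respect to the allyl cation, enol-exo) through a chair-like transition state. C3 is set by the (E) geometry of the allyl terminus together with the face dictated by C5, whose aryl group sits equatorial in the chair, so the benzofuranyl group ends up equatorial and cis to the C5 aryl group; C4 is set by allylic strain in the enolate, which places the aroyl group equatorial and trans to both neighbours, and any C4 epimer should drain to this all-equatorial isomer by Sc-mediated enolisation. Both C1 epimers and either C4 epimer of 32 converge because C1 and C4 are planar in 33. The step needs heterolysis of C1–C4 in preference to the benzylic C4–C5 bond and to Grob-type fragmentation into chalcone and diene; the far better stabilised tertiary allylic cation, the weaker donor ability of silyloxy-substituted aryl groups and the low temperature should secure this.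

Step 15
Reactants: 34 heptakis-TBS ether of the target
Product: 35 (2,4-dihydroxyphenyl)[(1R,2R,6S)-2-[4,6-dihydroxy-2-(3-hydroxyphenyl)-1-benzofuran-5-yl]-6-(2,4-dihydroxyphenyl)-4-methylcyclohex-3-en-1-yl]methanone (CNP0221531.1)
Conditions: TBAF, AcOH (1:1), THF, degassed, 0 °C → rt
Reagents that add atoms: none
Why: Fluoride cleaves all seven aryl silyl ethers, and the acetic acid buffer protonates the phenoxides as they form, so neither the alkene, the ketone nor the stereocenters (C4 already in its thermodynamic configuration) should be affected.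

**Compound list**

1 | 4-bromobenzene-1,3-diol | Oc1ccc(Br)c(O)c1 | starting material
2 | tert-butyldimethylsilyl chloride | C[Si](C)(Cl)C(C)(C)C | starting material
3 | 1-bromo-2,4-bis(TBS-oxy)benzene | Brc1ccc(O[Si](C)(C)C(C)(C)C)cc1O[Si](C)(C)C(C)(C)C | intermediate
4 | triisopropyl borate | CC(C)OB(OC(C)C)OC(C)C | starting material
5 | water | O | starting material
6 | [2,4-bis(TBS-oxy)phenyl]lithium | [Li]c1ccc(O[Si](C)(C)C(C)(C)C)cc1O[Si](C)(C)C(C)(C)C | intermediate
7 | diisopropyl [2,4-bis(TBS-oxy)phenyl]boronate | CC(C)OB(OC(C)C)c1ccc(O[Si](C)(C)C(C)(C)C)cc1O[Si](C)(C)C(C)(C)C | intermediate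
8 | [2,4-bis(TBS-oxy)phenyl]boronic acid | OB(O)c1ccc(O[Si](C)(C)C(C)(C)C)cc1O[Si](C)(C)C(C)(C)C | intermediate
9 | benzene-1,3,5-triol (phloroglucinol) | Oc1cc(O)cc(O)c1 | starting material
10 | 5-(TBS-oxy)benzene-1,3-diol | Oc1cc(O)cc(O[Si](C)(C)C(C)(C)C)c1 | intermediate
11 | iodine | II | starting material
12 | 5-(TBS-oxy)-2-iodobenzene-1,3-diol | Oc1cc(O[Si](C)(C)C(C)(C)C)cc(O)c1I | intermediate
13 | 3-ethynylphenol | Oc1cccc(C#C)c1 | starting material
14 | tert-butyl(3-ethynylphenoxy)dimethylsilane | C#Cc1cccc(O[Si](C)(C)C(C)(C)C)c1 | intermediate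
15 | 5-(TBS-oxy)-2-{[3-(TBS-oxy)phenyl]ethynyl}benzene-1,3-diol | Oc1cc(O[Si](C)(C)C(C)(C)C)cc(O)c1C#Cc1cccc(O[Si](C)(C)C(C)(C)C)c1 | intermediate
16 | 6-(TBS-oxy)-2-[3-(TBS-oxy)phenyl]-1-benzofuran-4-ol | Oc1cc(O[Si](C)(C)C(C)(C)C)cc2oc(-c3cccc(O[Si](C)(C)C(C)(C)C)c3)cc12 | intermediate
17 | paraformaldehyde (formaldehyde unit) | C=O | starting material
18 | 5-(hydroxymethyl)-6-(TBS-oxy)-2-[3-(TBS-oxy)phenyl]-1-benzofuran-4-ol | OCc1c(O)c2cc(-c3cccc(O[Si](C)(C)C(C)(C)C)c3)oc2cc1O[Si](C)(C)C(C)(C)C | intermediate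
19 | 4-hydroxy-6-(TBS-oxy)-2-[3-(TBS-oxy)phenyl]-1-benzofuran-5-carbaldehyde | O=Cc1c(O)c2cc(-c3cccc(O[Si](C)(C)C(C)(C)C)c3)oc2cc1O[Si](C)(C)C(C)(C)C | intermediate
20 | tert-butyldimethylsilyl trifluoromethanesulfonate | C[Si](C)(OS(=O)(=O)C(F)(F)F)C(C)(C)C | starting material
21 | 4,6-bis(TBS-oxy)-2-[3-(TBS-oxy)phenyl]-1-benzofuran-5-carbaldehyde | O=Cc1c(O[Si](C)(C)C(C)(C)C)c2cc(-c3cccc(O[Si](C)(C)C(C)(C)C)c3)oc2cc1O[Si](C)(C)C(C)(C)C | intermediate
22 | 1-(triphenyl-λ5-phosphanylidene)propan-2-one | CC(=O)C=P(c1ccccc1)(c1ccccc1)c1ccccc1 | starting material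
23 | (E)-4-(BF)but-3-en-2-one | CC(=O)/C=C/c1c(O[Si](C)(C)C(C)(C)C)c2cc(-c3cccc(O[Si](C)(C)C(C)(C)C)c3)oc2cc1O[Si](C)(C)C(C)(C)C | intermediate
24 | cyclopropyldiphenylsulfonium tetrafluoroborate | c1ccc(cc1)[S+](C1CC1)c1ccccc1.F[B-](F)(F)F | starting material
25 | 2-methyl-2-[(E)-2-(BF)ethenyl]-1-oxaspiro[2.2]pentane (racemic) | CC1(/C=C/c2c(O[Si](C)(C)C(C)(C)C)c3cc(-c4cccc(O[Si](C)(C)C(C)(C)C)c4)oc3cc2O[Si](C)(C)C(C)(C)C)OC12CC2 | intermediate
26 | 2-methyl-2-[(E)-2-(BF)ethenyl]cyclobutan-1-one (racemic) | CC1(/C=C/c2c(O[Si](C)(C)C(C)(C)C)c3cc(-c4cccc(O[Si](C)(C)C(C)(C)C)c4)oc3cc2O[Si](C)(C)C(C)(C)C)CCC1=O | intermediate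
27 | N-phenylbis(trifluoromethanesulfonimide) | O=S(=O)(N(c1ccccc1)S(=O)(=O)C(F)(F)F)C(F)(F)F | starting material
28 | potassium 4-methyl-4-[(E)-2-(BF)ethenyl]cyclobut-1-en-1-olate (racemic) | CC1(/C=C/c2c(O[Si](C)(C)C(C)(C)C)c3cc(-c4cccc(O[Si](C)(C)C(C)(C)C)c4)oc3cc2O[Si](C)(C)C(C)(C)C)CC=C1[O-].[K+] | intermediate
29 | 4-methyl-4-[(E)-2-(BF)ethenyl]cyclobut-1-en-1-yl trifluoromethanesulfonate (racemic) | CC1(/C=C/c2c(O[Si](C)(C)C(C)(C)C)c3cc(-c4cccc(O[Si](C)(C)C(C)(C)C)c4)oc3cc2O[Si](C)(C)C(C)(C)C)CC=C1OS(=O)(=O)C(F)(F)F | intermediate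
30 | carbon monoxide | [C-]#[O+] | starting material
31 | (RA){4-methyl-4-[(E)-2-(BF)ethenyl]cyclobut-1-en-1-yl}methanone (racemic) | CC1(/C=C/c2c(O[Si](C)(C)C(C)(C)C)c3cc(-c4cccc(O[Si](C)(C)C(C)(C)C)c4)oc3cc2O[Si](C)(C)C(C)(C)C)CC=C1C(=O)c1ccc(O[Si](C)(C)C(C)(C)C)cc1O[Si](C)(C)C(C)(C)C | intermediate
32 | (RA){(1R,2S)-2-(RA)-4-methyl-4-[(E)-2-(BF)ethenyl]cyclobutyl}methanone, both epimers at the quaternary carbon | CC1(/C=C/c2c(O[Si](C)(C)C(C)(C)C)c3cc(-c4cccc(O[Si](C)(C)C(C)(C)C)c4)oc3cc2O[Si](C)(C)C(C)(C)C)C[C@H](c2ccc(O[Si](C)(C)C(C)(C)C)cc2O[Si](C)(C)C(C)(C)C)[C@H]1C(=O)c1ccc(O[Si](C)(C)C(C)(C)C)cc1O[Si](C)(C)C(C)(C)C | intermediate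
33 | ring-opened zwitterion (enolate at C4, (E)-allyl cation C1–C2–C3, C5 (S) intact; scandium-bound in the flask) | C[C+](/C=C/c1c(O[Si](C)(C)C(C)(C)C)c2cc(-c3cccc(O[Si](C)(C)C(C)(C)C)c3)oc2cc1O[Si](C)(C)C(C)(C)C)C[C@H](c1ccc(O[Si](C)(C)C(C)(C)C)cc1O[Si](C)(C)C(C)(C)C)C=C([O-])c1ccc(O[Si](C)(C)C(C)(C)C)cc1O[Si](C)(C)C(C)(C)C | intermediate
34 | (RA)[(1R,2R,6S)-2-(BF)-6-(RA)-4-methylcyclohex-3-en-1-yl]methanone | CC1=C[C@@H](c2c(O[Si](C)(C)C(C)(C)C)cc3oc(-c4cccc(O[Si](C)(C)C(C)(C)C)c4)cc3c2O[Si](C)(C)C(C)(C)C)[C@H](C(=O)c2ccc(O[Si](C)(C)C(C)(C)C)cc2O[Si](C)(C)C(C)(C)C)[C@@H](c2ccc(O[Si](C)(C)C(C)(C)C)cc2O[Si](C)(C)C(C)(C)C)C1 | intermediate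
35 | (2,4-dihydroxyphenyl)[(1R,2R,6S)-2-[4,6-dihydroxy-2-(3-hydroxyphenyl)-1-benzofuran-5-yl]-6-(2,4-dihydroxyphenyl)-4-methylcyclohex-3-en-1-yl]methanone | CC1=C[C@@H](c2c(O)cc3oc(-c4cccc(O)c4)cc3c2O)[C@H](C(=O)c2ccc(O)cc2O)[C@@H](c2ccc(O)cc2O)C1 | target

**Step count and risks**

Total steps: 15. Longest linear sequence: 12 steps (steps 3, 4 and 6–15, from phloroglucinol).

Steps most likely to fail:

1. Step 14 (Proposed new method). The ion pair may fragment in a Grob-type manner into chalcone and diene, which would recombine without the C5 information. The benzylic C4–C5 bond may ionise in competition, which would epimerise C5. Closure may also go through a boat-like transition state and give the C3 epimer. Fallback: the same bond reorganisation is run under single-electron oxidation instead of Lewis acid, as the hole-catalysed vinylcyclobutane-to-cyclohexene rearrangement of aryl-conjugated vinylcyclobutanes (tris(4-bromophenyl)aminium hexachloroantimonate (cat.), 2,6-di-tert-butylpyridine, CH2Cl2, 0 °C). Oxidation of the benzofuranyl-styrene unit cleaves the same C1–C4 bond as a distonic radical cation and recloses at C3. The fallback sets out from 32 and returns at 34, and makes no new compound (F0).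

2. Step 13. Carbometalation may be slow and poorly face-selective, because a 1-aroylcyclobutene with an adjacent quaternary carbon lies outside the cyclobutene-1-carboxylates on which this addition is established, and protodeboronation of the electron-rich boronic acid competes. Fallback: setting out from triflate 29, methoxycarbonylation (Pd(OAc)2, PPh3, CO, MeOH, Et3N, DMF, rt) gives methyl 4-methyl-4-[(E)-2-(BF)ethenyl]cyclobut-1-ene-1-carboxylate F1. The same Rh/chiral diene arylation with 8, now on the established ester class, gives methyl (1R,2S)-2-(RA)-4-methyl-4-[(E)-2-(BF)ethenyl]cyclobutane-1-carboxylate F2. Treatment with Me(MeO)NH·HCl and i-PrMgCl (THF, −20 °C) gives the N-methoxy-N-methyl amide F3. Addition of aryllithium 6 (from 3 and n-BuLi, −78 °C) then returns to the route at 32.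

3. Step 10. The sulfur ylide may add in conjugate fashion (spiropentane formation) or merely enolise the methyl ketone instead of adding to the carbonyl group. Fallback: setting out from enone 23, 1-lithio-1-(phenylsulfanyl)cyclopropane (cyclopropyl phenyl sulfide, n-BuLi, THF, 0 °C, then −78 °C) adds 1,2 to give (E)-4-(BF)-2-[1-(phenylsulfanyl)cyclopropyl]but-3-en-2-ol F4. Catalytic TsOH·H2O in wet benzene then drives the cyclopropylcarbinyl-to-cyclobutyl shift with loss of the thiol and returns to the route at 26.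

Further compounds
F0 | step 14 | none | none
F1 | step 13 | methyl 4-methyl-4-[(E)-2-(BF)ethenyl]cyclobut-1-ene-1-carboxylate (racemic) | CC1(/C=C/c2c(O[Si](C)(C)C(C)(C)C)c3cc(-c4cccc(O[Si](C)(C)C(C)(C)C)c4)oc3cc2O[Si](C)(C)C(C)(C)C)CC=C1C(=O)OC
F2 | step 13 | methyl (1R,2S)-2-(RA)-4-methyl-4-[(E)-2-(BF)ethenyl]cyclobutane-1-carboxylate (both epimers at the quaternary carbon) | CC1(/C=C/c2c(O[Si](C)(C)C(C)(C)C)c3cc(-c4cccc(O[Si](C)(C)C(C)(C)C)c4)oc3cc2O[Si](C)(C)C(C)(C)C)C[C@H](c2ccc(O[Si](C)(C)C(C)(C)C)cc2O[Si](C)(C)C(C)(C)C)[C@H]1C(=O)OC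
F3 | step 13 | (1R,2S)-N-methoxy-N-methyl-2-(RA)-4-methyl-4-[(E)-2-(BF)ethenyl]cyclobutane-1-carboxamide (both epimers at the quaternary carbon) | CC1(/C=C/c2c(O[Si](C)(C)C(C)(C)C)c3cc(-c4cccc(O[Si](C)(C)C(C)(C)C)c4)oc3cc2O[Si](C)(C)C(C)(C)C)C[C@H](c2ccc(O[Si](C)(C)C(C)(C)C)cc2O[Si](C)(C)C(C)(C)C)[C@H]1C(=O)N(C)OC
F4 | step 10 | (E)-4-(BF)-2-[1-(phenylsulfanyl)cyclopropyl]but-3-en-2-ol (racemic) | CC(O)(/C=C/c1c(O[Si](C)(C)C(C)(C)C)c2cc(-c3cccc(O[Si](C)(C)C(C)(C)C)c3)oc2cc1O[Si](C)(C)C(C)(C)C)C1(Sc2ccccc2)CC1
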